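**Retrosynthetic overview**
- The target is the diacetate of a bis-oxepanone diol; both 2,2-dimethyloxepan-3-ones come last, by a two-fold CMe2-inserting ring expansion (1,2-shift of the ring oxygen) of a bis-δ-lactone.
- The two halves differ only at C10: the axial tertiary alcohol comes from methyl addition to a ketone, the equatorial one from hydration of an exocyclic alkene.
- The central C12–C12' bond is made by radical conjugate addition of a borane (from the allylic-alcohol half) to the α-methylene ketone half; both halves come from one bicyclic enone.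
- That enone comes from (S)-4-hydroxy-3-methylcyclohexenone by conjugate addition anti to the C7 oxygen (quaternary C6), Mannich methylenation and acetal ring closure.
- Ring order: cyclohexane (bought) → trans-fused tetrahydropyran acetal → δ-lactone → oxepanone.

Assumption: locants are squalene-type (C2 = CMe2, C3 = C=O, C6 = C–Me at the ring fusion, C7 = CH–O, C10 = C(Me)–OAc, C11 = CH, C12 = linker CH2; primes for the second-written half). The SMILES is read as (6S,7S,10R,11S,6'S,7'S,10'S,11'S), i.e. not C2-symmetric: axial OAc at C10, equatorial OAc at C10'. The L-fructose-derived Shi ketone and Me2CBr2 are taken as purchasable.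

**Route**

Step 1
Reactants: 1 3-methylcyclohex-2-en-1-one
Product: 2 7-methyl-1,4-dioxaspiro[4.5]dec-7-ene
Conditions: HOCH2CH2OH, p-TsOH (cat.), benzene, reflux, Dean–Stark
Reagents that add atoms: ethylene glycol, OCCO
Why: Acid-catalysed ketalization with migration of the double bond out of conjugation (deconjugative ketalization) gives the β,γ-unsaturated ketal; no stereocentre is formed.

Step 2
Reactants: 2 7-methyl-1,4-dioxaspiro[4.5]dec-7-ene
Product: 3 (7R,8S)-7,8-epoxy-7-methyl-1,4-dioxaspiro[4.5]decane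
Conditions: L-fructose-derived Shi ketone (30 mol %), KHSO5 (Oxone), K2CO3, Bu4NHSO4, MeCN–(MeO)2CH2–aq. buffer pH 10.5, 0 °C
Reagents that add atoms: potassium peroxymonosulfate, [K+].[O-]S(=O)(=O)OO
Why: Shi asymmetric epoxidation of a trisubstituted alkene; the chiral dioxirane (catalyst enantiomer chosen by the spiro transition-state model) sets both epoxide carbons, and C8 becomes C7 of the target.

Step 3
Reactants: 3 (7R,8S)-7,8-epoxy-7-methyl-1,4-dioxaspiro[4.5]decane
Product: 5 (S)-4-hydroxy-3-methylcyclohex-2-en-1-one, via epoxy ketone 4 (not isolated)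
Conditions: 1 M HCl (cat.), THF–H2O, rt; then Et3N
Reagents that add atoms: water, O
Why: Ketal hydrolysis, then β-elimination of the β,γ-epoxy ketone (E1cB-type epoxide opening) gives the γ-hydroxy enone; the C–O bond at the carbinol carbon is untouched, so its configuration is kept.

Step 4
Reactants: 5 (S)-4-hydroxy-3-methylcyclohex-2-en-1-one; 6 2-(2-bromoethyl)-1,3-dioxolane
Product: 9 (3S,4S)-2-[(dimethylamino)methyl]-3-[2-(1,3-dioxolan-2-yl)ethyl]-3-methyl-4-[(trimethylsilyl)oxy]cyclohexan-1-one (C2 epimers), via silyloxy enone 7 (not isolated), via bis-silyl enol ether 8 (not isolated)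
Conditions: i-PrMgCl (1 equiv), THF, −78 → 0 °C, TMSCl; then BrMgCH2CH2CH(OCH2CH2O) (from 6, Mg, THF), CuBr·SMe2 (10 mol %), TMSCl, HMPA, −78 → −30 °C; then Me2N=CH2+ I−, CH2Cl2, rt; aq. NaHCO3
Reagents that add atoms: chlorotrimethylsilane, C[Si](C)(C)Cl; N,N-dimethylmethyleneiminium iodide, C=[N+](C)C.[I-]
Why: Cu-catalysed Grignard conjugate addition with TMSCl anti to the C7 silyloxy group sets the quaternary C6, and the regiodefined silyl enol ether undergoes a Mannich reaction with the iminium salt to place C12 on C11.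

Step 5
Reactants: 9 (3S,4S)-2-[(dimethylamino)methyl]-3-[2-(1,3-dioxolan-2-yl)ethyl]-3-methyl-4-[(trimethylsilyl)oxy]cyclohexan-1-one
Product: 12 (4aS,8aS)-2-methoxy-4a-methyl-5-methylideneoctahydro-6H-chromen-6-one (anomer mixture at C2), via acetal amine hydrochloride 10 (not isolated), via ammonium iodide 11 (not isolated)
Conditions: HCl (1.3 equiv), MeOH–CH2Cl2, rt; evaporate; then K2CO3, MeI, CH2Cl2–H2O, rt
Reagents that add atoms: methanol, CO
Why: Desilylation and transacetalization close the trans-fused tetrahydropyran (this locks the C6 methyl axial), and quaternization followed by E1cB elimination of trimethylamine (Mannich-base methylenation) gives the α-methylene ketone.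

Step 6
Reactants: 12 (4aS,8aS)-2-methoxy-4a-methyl-5-methylideneoctahydro-6H-chromen-6-one
Product: 13 (4aS,6R,8aS)-2-methoxy-4a,6-dimethyl-5-methylideneoctahydro-2H-chromen-6-ol
Conditions: MeLi, CeCl3, THF, −78 °C
Reagents that add atoms: methyllithium, [Li]C
Why: Organocerium 1,2-addition to the enone carbonyl; axial attack is blocked by the axial angular methyl, so methyl enters equatorially and the OH is axial (10R, as in the first half of the target).

Step 7
Reactants: 13 (4aS,6R,8aS)-2-methoxy-4a,6-dimethyl-5-methylideneoctahydro-2H-chromen-6-ol; 12 (4aS,8aS)-2-methoxy-4a-methyl-5-methylideneoctahydro-6H-chromen-6-one (1.5 equiv)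
Product: 15 (4aS,5S,8aS)-5-{2-[(4aS,5S,6R,8aS)-6-hydroxy-2-methoxy-4a,6-dimethyloctahydro-2H-chromen-5-yl]ethyl}-2-methoxy-4a-methyloctahydro-6H-chromen-6-one, via bis-boron intermediate 14 (not isolated)
Conditions: catecholborane (3 equiv), MeC(O)NMe2 (10 mol %), CH2Cl2, 40 °C; then 12, DMPU, H2O, air (O2, cat.), rt; then DBU, CH2Cl2
Reagents that add atoms: none
Why: Hydroboration of the 1,1-disubstituted alkene from the face opposite the axial C6 methyl and axial C10 oxygen sets C11 (H axial, CH2B equatorial), and the B-alkylcatecholborane adds as a primary radical to the α-methylene ketone in an O2-initiated chain (radical conjugate addition of organoboranes to enones) to form C12–C12'; C11' is set by enolate protonation and DBU equilibration to the equatorial side chain.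

Step 8
Reactants: 15 keto alcohol (name as in step 7)
Product: 16 (4aS,5S,6R,8aS)-2-methoxy-5-{2-[(4aS,5R,8aS)-2-methoxy-4a-methyl-6-methylideneoctahydro-2H-chromen-5-yl]ethyl}-4a,6-dimethyloctahydro-2H-chromen-6-ol
Conditions: Ph3PCH3Br, KOt-Bu, toluene, 80 °C
Reagents that add atoms: methyltriphenylphosphonium bromide, C[P+](c1ccccc1)(c1ccccc1)c1ccccc1.[Br-]
Why: Wittig methylenation of the hindered ketone; C11' keeps its thermodynamically preferred equatorial configuration under the basic conditions (the 5R label is only a change in CIP priorities).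

Step 9
Reactants: 16 hydroxy alkene (name as in step 8)
Product: 17 (4aS,5S,6R,8aS)-5-{2-[(4aS,5S,6S,8aS)-6-hydroxy-2-methoxy-4a,6-dimethyloctahydro-2H-chromen-5-yl]ethyl}-2-methoxy-4a,6-dimethyloctahydro-2H-chromen-6-ol
Conditions: Mn(dpm)3 (10 mol %), PhSiH3, O2 (1 atm), i-PrOH–CH2Cl2, 0 °C → rt
Reagents that add atoms: dioxygen, O=O
Why: Mukaiyama hydration (metal-hydride hydrogen-atom transfer, Markovnikov); the tertiary C10' radical is trapped by O2 from the equatorial face, away from the axial angular methyl, giving the equatorial OH and axial methyl (10'S).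

Step 10
Reactants: 17 diol bis(methyl acetal) (name as in step 9)
Product: 18 (4aS,5S,6R,8aS)-6-hydroxy-5-{2-[(4aS,5S,6S,8aS)-6-hydroxy-4a,6-dimethyl-2-oxooctahydro-2H-chromen-5-yl]ethyl}-4a,6-dimethyloctahydro-2H-chromen-2-one
Conditions: CrO3, H2SO4, H2O–acetone, 0 °C → rt
Reagents that add atoms: water, O
Why: Jones oxidation; the lactol methyl ethers are hydrolysed in situ and oxidized to the trans-fused δ-lactones, while the tertiary alcohols cannot be oxidized.

Step 11
Reactants: 18 bis-δ-lactone diol (name as in step 10)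
Product: 20 (6S,7S,10R,11S,6'S,7'S,10'S,11'S)-bis-oxepanone diol (the target with OH in place of both OAc), via bis-bromolactol 19 (not isolated)
Conditions: Me2CBr2, n-BuLi (6 equiv each), THF–Et2O, −110 °C, then 18; AcOH, −100 °C; then AgBF4, 2,6-di-tert-butyl-4-methylpyridine, CH2Cl2, −40 °C → rt
Reagents that add atoms: 2,2-dibromopropane, CC(C)(Br)Br
Why: Proposed new method: LiCMe2Br adds to each lactone carbonyl (as in the known carbenoid homologation of esters to α-halo ketones) to give a cyclic bromo-hemiketal; AgBF4 then removes the tertiary bromide while the antiperiplanar ring oxygen bridges to the CMe2 carbon and the hemiketal OH collapses to C=O, so the ring oxygen shifts from C3 to C2 and the six-membered lactol becomes the 2,2-dimethyloxepan-3-one (semipinacol-type ring expansion with oxygen migrating; no new stereocentre); the closest known reaction types are silver-promoted semipinacol rearrangement of halohydrins with carbon migration, isomerization of epoxy ethers to α-alkoxy ketones, and ring expansions of cyclic ethers through bicyclic oxonium ions.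

Step 12
Reactants: 20 bis-oxepanone diol
Product: 21 target diacetate, (6S,7S,10R,11S,6'S,7'S,10'S,11'S)
Conditions: Ac2O, Bi(OTf)3 (5 mol %), MeCN, 0 °C → rt
Reagents that add atoms: acetic anhydride, CC(=O)OC(C)=O
Why: Lewis-acid-catalysed acetylation of both hindered tertiary alcohols with retention (O-acylation, no C–O cleavage); the α-alkoxy ketones are untouched.

**Compound list**
1 | 3-methylcyclohex-2-en-1-one | CC1=CC(=O)CCC1 | starting material
2 | 7-methyl-1,4-dioxaspiro[4.5]dec-7-ene | CC1=CCCC2(C1)OCCO2 | intermediate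
3 | (7R,8S)-7,8-epoxy-7-methyl-1,4-dioxaspiro[4.5]decane | O1CCOC12CC[C@@H]3O[C@]3(C)C2 | intermediate
4 | (3R,4S)-3,4-epoxy-3-methylcyclohexan-1-one | O=C1CC[C@@H]2O[C@]2(C)C1 | intermediate
5 | (S)-4-hydroxy-3-methylcyclohex-2-en-1-one | O=C1CC[C@H](O)C(C)=C1 | intermediate
6 | 2-(2-bromoethyl)-1,3-dioxolane | BrCCC1OCCO1 | starting material
7 | (S)-3-methyl-4-[(trimethylsilyl)oxy]cyclohex-2-en-1-one | O=C1CC[C@H](O[Si](C)(C)C)C(C)=C1 | intermediate
8 | (3S,4S)-3-[2-(1,3-dioxolan-2-yl)ethyl]-3-methyl-1,4-bis[(trimethylsilyl)oxy]cyclohex-1-ene | C[Si](C)(C)OC1=C[C@](C)(CCC2OCCO2)[C@@H](O[Si](C)(C)C)CC1 | intermediate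
9 | (3S,4S)-2-[(dimethylamino)methyl]-3-[2-(1,3-dioxolan-2-yl)ethyl]-3-methyl-4-[(trimethylsilyl)oxy]cyclohexan-1-one (C2 epimers) | O=C1CC[C@H](O[Si](C)(C)C)[C@@](C)(CCC2OCCO2)C1CN(C)C | intermediate
10 | (4aS,8aS)-5-[(dimethylamino)methyl]-2-methoxy-4a-methyloctahydro-6H-chromen-6-one hydrochloride | O=C1CC[C@@H]2OC(OC)CC[C@@]2(C)C1CN(C)C.Cl | intermediate
11 | [(4aS,8aS)-2-methoxy-4a-methyl-6-oxooctahydro-2H-chromen-5-yl]-N,N,N-trimethylmethanaminium iodide | O=C1CC[C@@H]2OC(OC)CC[C@@]2(C)C1C[N+](C)(C)C.[I-] | intermediate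
12 | (4aS,8aS)-2-methoxy-4a-methyl-5-methylideneoctahydro-6H-chromen-6-one | O=C1CC[C@@H]2OC(OC)CC[C@@]2(C)C1=C | intermediate
13 | (4aS,6R,8aS)-2-methoxy-4a,6-dimethyl-5-methylideneoctahydro-2H-chromen-6-ol | O[C@]1(C)CC[C@@H]2OC(OC)CC[C@@]2(C)C1=C | intermediate
14 | catechol borate of (4aS,5S,6R,8aS)-5-[(1,3,2-benzodioxaborol-2-yl)methyl]-2-methoxy-4a,6-dimethyloctahydro-2H-chromen-6-ol | O(B3Oc4ccccc4O3)[C@]1(C)CC[C@@H]2OC(OC)CC[C@@]2(C)[C@@H]1CB1Oc2ccccc2O1 | intermediate
15 | keto alcohol, half A 6-hydroxy (4aS,5S,6R,8aS), half B 6-oxo (4aS,5S,8aS), joined C5–CH2CH2–C5' | O[C@]1(C)CC[C@@H]2OC(OC)CC[C@@]2(C)[C@@H]1CC[C@H]1[C@]2(C)CCC(OC)O[C@H]2CCC1=O | intermediate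
16 | hydroxy alkene, half B 6-methylidene | O[C@]1(C)CC[C@@H]2OC(OC)CC[C@@]2(C)[C@@H]1CC[C@H]1[C@]2(C)CCC(OC)O[C@H]2CCC1=C | intermediate
17 | diol bis(methyl acetal), half A 6R (axial OH), half B 6S (equatorial OH) | O[C@]1(C)CC[C@@H]2OC(OC)CC[C@@]2(C)[C@@H]1CC[C@H]1[C@]2(C)CCC(OC)O[C@H]2CC[C@]1(C)O | intermediate
18 | bis-δ-lactone diol | O[C@]1(C)CC[C@@H]2OC(=O)CC[C@@]2(C)[C@@H]1CC[C@H]1[C@]2(C)CCC(=O)O[C@H]2CC[C@]1(C)O | intermediate
19 | bis(2-hydroxy-2-(2-bromopropan-2-yl)tetrahydropyran) diol (bromo-lactol) | O[C@]1(C)CC[C@@H]2OC(O)(C(C)(C)Br)CC[C@@]2(C)[C@@H]1CC[C@H]1[C@]2(C)CCC(O)(C(C)(C)Br)O[C@H]2CC[C@]1(C)O | intermediate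
20 | (6S,7S,10R,11S,6'S,7'S,10'S,11'S)-bis(2,2-dimethyloxepan-3-one) diol | O[C@]1(C)CC[C@@H]2OC(C)(C)C(=O)CC[C@@]2(C)[C@@H]1CC[C@H]1[C@]2(C)CCC(=O)C(C)(C)O[C@H]2CC[C@]1(C)O | intermediate
21 | target diacetate CNP0325605.1 | CC(=O)O[C@]1(C)CC[C@@H]2OC(C)(C)C(=O)CC[C@@]2(C)[C@@H]1CC[C@H]1[C@]2(C)CCC(=O)C(C)(C)O[C@H]2CC[C@]1(C)OC(C)=O | target

**Step count and risks**
Total steps: 12. Longest linear sequence: 12 (compound 13 is made from 12, which is also its coupling partner).

Steps most likely to fail: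

Step 11 (the new ring expansion). The bromo-hemiketal may instead close to an epoxy ether, or undergo methyl shift or elimination. The fallback uses known reactions, sets out from 18 and returns at 20. i-Bu2AlH reduces both lactones to the bis-lactol F3. Wittig reaction with Ph3P=CMe2 gives the tetraol bis(trisubstituted alkene) F4. mCPBA gives the bis-epoxide F5. Acid (CSA) promotes 7-endo opening at the tertiary epoxide carbon to the bis(2,2-dimethyloxepan-3-ol) F6. Dess–Martin periodinane oxidizes the two secondary alcohols to 20. This builds the seven-membered rings by direct closure instead of ring expansion.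

Step 7 (fragment union). Hydroboration of the hindered alkene may be slow, and the radical addition runs at near 1:1 stoichiometry. The fallback sets out from 12 and returns at 15. SmI2/HMPA/t-BuOH reductive β,β-hydrodimerization of 12 gives the C2-symmetric 1,6-diketone F1, with both C11 centres set thermodynamically. MeLi/CeCl3 (1 equiv) then adds once, from the equatorial face, to give 15; this is statistical, and unreacted diketone is recycled.

Step 9 (hydration). The facial selectivity of O2 trapping may be only moderate. The fallback sets out from 16 and returns at 17. mCPBA epoxidizes the exocyclic alkene from the equatorial face to the spiro-epoxide F2, and LiEt3BH opens it at the CH2 carbon to give the equatorial tertiary alcohol 17.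

Further compounds
F1 | step 7 | C2-symmetric 1,6-diketone, 5,5'-(ethane-1,2-diyl)bis[(4aS,5S,8aS)-2-methoxy-4a-methyloctahydro-6H-chromen-6-one] | O=C1CC[C@@H]2OC(OC)CC[C@@]2(C)[C@@H]1CC[C@H]1[C@]2(C)CCC(OC)O[C@H]2CCC1=O
F2 | step 9 | spiro-epoxide of 16 (epoxide oxygen equatorial at C10') | O[C@]1(C)CC[C@@H]2OC(OC)CC[C@@]2(C)[C@@H]1CC[C@H]1[C@]2(C)CCC(OC)O[C@H]2CC[C@@]13CO3
F3 | step 11 | bis-lactol diol | O[C@]1(C)CC[C@@H]2OC(O)CC[C@@]2(C)[C@@H]1CC[C@H]1[C@]2(C)CCC(O)O[C@H]2CC[C@]1(C)O
F4 | step 11 | tetraol with two 4-methylpent-3-enyl chains | O[C@]1(C)CC[C@H](O)[C@@](C)(CCC=C(C)C)[C@@H]1CC[C@@H]1[C@@](C)(O)CC[C@H](O)[C@@]1(C)CCC=C(C)C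
F5 | step 11 | tetraol bis-epoxide | O[C@]1(C)CC[C@H](O)[C@@](C)(CCC2OC2(C)C)[C@@H]1CC[C@@H]1[C@@](C)(O)CC[C@H](O)[C@@]1(C)CCC1OC1(C)C
F6 | step 11 | bis(2,2-dimethyloxepan-3-ol) diol | O[C@]1(C)CC[C@@H]2OC(C)(C)C(O)CC[C@@]2(C)[C@@H]1CC[C@H]1[C@]2(C)CCC(O)C(C)(C)O[C@H]2CC[C@]1(C)O
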